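**Strategy.** Iridoid numbering is used (C1 acetal carbon, O2, C3=C4, C5/C9 ring fusion, C6–C8 cyclopentane, C10 on C8, C11 on C4). The dihydropyran ring is disconnected across O2–C3 and C4–C5, leaving a cyclopentenone carboxylic acid and methyl propiolate. Two features are exploited: the C7 hydroxyl lies β to C5 (C5–C6–C7), so a C7 ketone makes C5 a Michael acceptor, and O2–C3=C4–C11 is a β-oxyacrylate, the adduct of an O-nucleophile with a propiolate. One amine-catalysed oxa-Michael/Michael annulation joins the C1 carboxyl oxygen to C3 and C4 to C5, closing the cis-fused pyranone and setting C5. The precursor comes from a carbene-catalysed Michael/benzoin cascade.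

Key step: step 5

Remarks: (3S)-3-methylpentanoic acid is taken as commercially available. Both antipodes of the triazolium precatalyst in step 2 are available; the one that delivers (1S,2R)-6 is to be identified in the first run. Lactols 14 and 15 are drawn as the 1β-OH anomer (OH cis to H-9), which should predominate at equilibrium.

Step 1
Reactants: 1 methyl 4-chloro-3-oxobutanoate; 2 4-methoxybenzyl alcohol
Product: 3 methyl 4-[(4-methoxybenzyl)oxy]-3-oxobutanoate
Conditions: NaH (2.2 equiv), THF, 0 °C → rt; aq. NH4Cl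
Reagents that add atoms: none
Why: Williamson ether synthesis, in which the alkoxide displaces the activated α-chloro ketone chloride while the β-ketoester is masked as its sodium enolate.

Step 2
Reactants: 3 methyl 4-[(4-methoxybenzyl)oxy]-3-oxobutanoate; 4 acrolein
Product: 6 methyl (1S,2R)-2-hydroxy-2-{[(4-methoxybenzyl)oxy]methyl}-3-oxocyclopentane-1-carboxylate (OH cis to CO2Me), via keto aldehyde 5 (not isolated)
Conditions: Et3N (20 mol %), chiral aminoindanol-derived N-pentafluorophenyl triazolium tetrafluoroborate (10 mol %), CH2Cl2, rt, 4 (1.0 equiv) added over 6 h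
Reagents that add atoms: none
Why: Base-catalysed Michael addition to acrolein followed by carbene-catalysed intramolecular crossed aldehyde–ketone benzoin reaction (5-exo) run as a dynamic kinetic resolution: the chiral carbene selects the ketone face (C8, R), and the rapidly epimerising β-ketoester carbon (C9, S) should close through its hydrogen-bonded syn conformer with CO2Me cis to the new hydroxyl.

Step 3
Reactants: 6 methyl (1S,2R)-2-hydroxy-2-{[(4-methoxybenzyl)oxy]methyl}-3-oxocyclopentane-1-carboxylate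
Product: 7 (1S,2R)-2-hydroxy-2-{[(4-methoxybenzyl)oxy]methyl}-3-oxocyclopentane-1-carboxylic acid
Conditions: LiOH·H2O (1.5 equiv), THF/H2O, 0 °C; 1 M HCl to pH 3
Reagents that add atoms: lithium hydroxide, [Li+].[OH-]
Why: Saponification of the methyl ester, done at the saturated stage, where C9–H is only ester-activated and should not epimerise or allow double-bond migration.

Step 4
Reactants: 7 (1S,2R)-2-hydroxy-2-{[(4-methoxybenzyl)oxy]methyl}-3-oxocyclopentane-1-carboxylic acid
Product: 8 (1S,5R)-5-hydroxy-5-{[(4-methoxybenzyl)oxy]methyl}-4-oxocyclopent-2-ene-1-carboxylic acid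
Conditions: IBX (2 equiv), 4-methoxypyridine N-oxide (2 equiv), DMSO, 25 °C
Reagents that add atoms: none
Why: IBX dehydrogenation of the ketone through its enol; C8 is quaternary, so the double bond can only form at C5=C6, and the room-temperature ligand-modified reagent should spare the PMB ether.

Step 5
Reactants: 8 (1S,5R)-5-hydroxy-5-{[(4-methoxybenzyl)oxy]methyl}-4-oxocyclopent-2-ene-1-carboxylic acid; 9 methyl propiolate
Product: 11 methyl (4aS,7R,7aS)-7-hydroxy-7-{[(4-methoxybenzyl)oxy]methyl}-1,6-dioxo-1,4a,5,6,7,7a-hexahydrocyclopenta[c]pyran-4-carboxylate (cis-fused enol lactone), via ammonium enolate adduct 10 (not isolated)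
Conditions: DABCO (30 mol %), MeCN (0.05 M), 0 → 40 °C, 9 (1.3 equiv) added over 2 h
Reagents that add atoms: none
Why: Proposed new method: DABCO adds to methyl propiolate to give a β-ammonium acrylate, the carboxylate of 8 (O2) adds to its β-carbon (C3) to form the ammonium ester enolate 10, the enolate carbon (C4) attacks C5 of the tethered cyclopentenone, and E1cB loss of DABCO returns the catalyst and leaves the C3=C4 enol ether. The closest known reaction types are the tertiary-amine-catalysed tandem oxa-Michael/Michael [4+2] annulation of 2-hydroxyaryl Michael acceptors with alkynoates to 4H-chromenes and the amine-catalysed hydroacyloxylation of propiolates; the two have not been combined with a carboxylic acid as the O-nucleophile. The pyranone ring closes by a 6-exo-trig Michael addition. The only new stereocentre, C5, is set by C9: the four-atom tether C1–O2–C3–C4 can reach C5 only on the face that carries the carboxyl group, which gives the cis ring fusion (H-5 and H-9 cis). The step needs O-selectivity for the acid over the tertiary C8 hydroxyl, which the much higher acidity of the acid and the hindrance of the alcohol should secure. It also needs ring closure to outrun loss of DABCO to the open (E)-β-acyloxyacrylate; that leak should be reversible through re-addition of DABCO, so the irreversible cyclisation should drain it.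

Step 6
Reactants: 11 methyl (4aS,7R,7aS)-7-hydroxy-7-{[(4-methoxybenzyl)oxy]methyl}-1,6-dioxo-1,4a,5,6,7,7a-hexahydrocyclopenta[c]pyran-4-carboxylate
Product: 12 methyl (4aS,6S,7R,7aS)-6,7-dihydroxy-7-{[(4-methoxybenzyl)oxy]methyl}-1-oxo-1,4a,5,6,7,7a-hexahydrocyclopenta[c]pyran-4-carboxylate (trans-6,7-diol)
Conditions: Me4NBH(OAc)3 (5 equiv), MeCN/AcOH (1:1), −30 °C
Reagents that add atoms: none
Why: Hydroxyl-directed triacetoxyborohydride reduction: the C8 hydroxyl binds boron and delivers hydride intramolecularly to the concave face of the C7 ketone, which should place the C7 hydroxyl trans to the C8 hydroxyl (6S) and leave the lactone and ester untouched.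

Step 7
Reactants: 12 methyl (4aS,6S,7R,7aS)-6,7-dihydroxy-7-{[(4-methoxybenzyl)oxy]methyl}-1-oxo-1,4a,5,6,7,7a-hexahydrocyclopenta[c]pyran-4-carboxylate
Product: 13 methyl (4aS,6S,7R,7aS)-7-{[(4-methoxybenzyl)oxy]methyl}-1-oxo-6,7-bis[(triethylsilyl)oxy]-1,4a,5,6,7,7a-hexahydrocyclopenta[c]pyran-4-carboxylate
Conditions: TESOTf (3 equiv), 2,6-lutidine, CH2Cl2, −78 → 0 °C
Reagents that add atoms: triethylsilyl triflate, CC[Si](CC)(CC)OS(=O)(=O)C(F)(F)F
Why: Silylation with the reactive silyl triflate converts both the secondary C7 and the tertiary C8 hydroxyl into TES ethers, masking them for the later acylations and for the DDQ step.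

Step 8
Reactants: 13 methyl (4aS,6S,7R,7aS)-7-{[(4-methoxybenzyl)oxy]methyl}-1-oxo-6,7-bis[(triethylsilyl)oxy]-1,4a,5,6,7,7a-hexahydrocyclopenta[c]pyran-4-carboxylate
Product: 14 (1R,4aS,6S,7R,7aS)-4-(hydroxymethyl)-7-{[(4-methoxybenzyl)oxy]methyl}-6,7-bis[(triethylsilyl)oxy]-1,4a,5,6,7,7a-hexahydrocyclopenta[c]pyran-1-ol (lactol, 1-OH cis to H-7a)
Conditions: DIBAL-H (4 equiv), CH2Cl2, −78 °C; Rochelle salt work-up
Reagents that add atoms: none
Why: DIBAL-H reduction at −78 °C should stop the enol lactone at the aluminium hemiacetal (lactol after work-up) and take the conjugated C11 ester to the allylic alcohol; the lactol should settle as the anomerically stabilised 1β-OH anomer.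

Step 9
Reactants: 14 (1R,4aS,6S,7R,7aS)-4-(hydroxymethyl)-7-{[(4-methoxybenzyl)oxy]methyl}-6,7-bis[(triethylsilyl)oxy]-1,4a,5,6,7,7a-hexahydrocyclopenta[c]pyran-1-ol
Product: 15 (1R,4aS,6S,7R,7aS)-4-{[(tert-butyldimethylsilyl)oxy]methyl}-7-{[(4-methoxybenzyl)oxy]methyl}-6,7-bis[(triethylsilyl)oxy]-1,4a,5,6,7,7a-hexahydrocyclopenta[c]pyran-1-ol
Conditions: TBSCl (1.1 equiv), imidazole, CH2Cl2, −20 → 0 °C
Reagents that add atoms: tert-butyldimethylsilyl chloride, CC(C)(C)[Si](C)(C)Cl
Why: Chemoselective silylation, in which the unhindered primary allylic C11 hydroxyl should react well before the lactol hydroxyl.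

Step 10
Reactants: 15 (1R,4aS,6S,7R,7aS)-4-{[(tert-butyldimethylsilyl)oxy]methyl}-7-{[(4-methoxybenzyl)oxy]methyl}-6,7-bis[(triethylsilyl)oxy]-1,4a,5,6,7,7a-hexahydrocyclopenta[c]pyran-1-ol; 16 (3S)-3-methylpentanoic acid
Product: 17 (1S,4aS,6S,7R,7aS)-4-{[(tert-butyldimethylsilyl)oxy]methyl}-7-{[(4-methoxybenzyl)oxy]methyl}-6,7-bis[(triethylsilyl)oxy]-1,4a,5,6,7,7a-hexahydrocyclopenta[c]pyran-1-yl (3S)-3-methylpentanoate
Conditions: EDC·HCl (1.5 equiv), DMAP (0.2 equiv), CH2Cl2, −20 → 0 °C
Reagents that add atoms: none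
Why: Steglich esterification on the lactol oxygen, which should retain the configuration of the predominant 1β lactol and give the acylal with the acyloxy group cis to H-9.

Step 11
Reactants: 17 (1S,4aS,6S,7R,7aS)-4-{[(tert-butyldimethylsilyl)oxy]methyl}-7-{[(4-methoxybenzyl)oxy]methyl}-6,7-bis[(triethylsilyl)oxy]-1,4a,5,6,7,7a-hexahydrocyclopenta[c]pyran-1-yl (3S)-3-methylpentanoate
Product: 18 (1S,4aS,6S,7R,7aS)-4-{[(tert-butyldimethylsilyl)oxy]methyl}-7-(hydroxymethyl)-6,7-bis[(triethylsilyl)oxy]-1,4a,5,6,7,7a-hexahydrocyclopenta[c]pyran-1-yl (3S)-3-methylpentanoate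
Conditions: DDQ (1.5 equiv), CH2Cl2/pH 7 phosphate buffer (10:1), 0 °C
Reagents that add atoms: none
Why: Oxidative PMB ether cleavage by DDQ (benzylic hydride abstraction, then hydrolysis of the oxocarbenium ion); the neighbouring C8 oxygen is silylated, so no p-methoxybenzylidene acetal can form.

Step 12
Reactants: 19 (E)-p-coumaric acid
Product: 21 (E)-4-[(tert-butyldimethylsilyl)oxy]cinnamic acid, via bis-silylated coumarate 20 (not isolated)
Conditions: TBSCl (2.5 equiv), imidazole, DMF, rt; then AcOH/THF/H2O (3:1:1), rt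
Reagents that add atoms: tert-butyldimethylsilyl chloride, CC(C)(C)[Si](C)(C)Cl
Why: Silylation of phenol and acid, then selective hydrolysis of the labile silyl ester while the aryl silyl ether stays.

Step 13
Reactants: 18 (1S,4aS,6S,7R,7aS)-4-{[(tert-butyldimethylsilyl)oxy]methyl}-7-(hydroxymethyl)-6,7-bis[(triethylsilyl)oxy]-1,4a,5,6,7,7a-hexahydrocyclopenta[c]pyran-1-yl (3S)-3-methylpentanoate; 21 (E)-4-[(tert-butyldimethylsilyl)oxy]cinnamic acid
Product: 22 fully silylated target: 18 with its C10 hydroxyl esterified by (E)-4-[(tert-butyldimethylsilyl)oxy]cinnamic acid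
Conditions: EDC·HCl (2 equiv), DMAP (0.5 equiv), CH2Cl2, 0 °C → rt
Reagents that add atoms: none
Why: Steglich esterification of the only free hydroxyl, the primary C10–OH, run directly after step 11 so that the C1 acyl group has no time to migrate.

Step 14
Reactants: 22 fully silylated target
Product: 23 (1S,4aS,6S,7R,7aS)-6,7-dihydroxy-4-(hydroxymethyl)-7-({[(2E)-3-(4-hydroxyphenyl)prop-2-enoyl]oxy}methyl)-1,4a,5,6,7,7a-hexahydrocyclopenta[c]pyran-1-yl (3S)-3-methylpentanoate (CNP0241834.1)
Conditions: HF·pyridine, excess pyridine, THF, 0 °C → rt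
Reagents that add atoms: none
Why: Fluoride-driven global desilylation (two TES ethers, primary and phenolic TBS ethers) under buffered conditions that should spare the acylal, the enol ether and both esters.

**Compound list**

1 | methyl 4-chloro-3-oxobutanoate | COC(=O)CC(=O)CCl | starting material
2 | 4-methoxybenzyl alcohol | COc1ccc(CO)cc1 | starting material
3 | methyl 4-[(4-methoxybenzyl)oxy]-3-oxobutanoate | COC(=O)CC(=O)COCc1ccc(OC)cc1 | intermediate
4 | acrolein | C=CC=O | starting material
5 | methyl 4-[(4-methoxybenzyl)oxy]-3-oxo-2-(3-oxopropyl)butanoate (epimerising at C2) | COC(=O)C(CCC=O)C(=O)COCc1ccc(OC)cc1 | intermediate (not isolated)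
6 | methyl (1S,2R)-2-hydroxy-2-{[(4-methoxybenzyl)oxy]methyl}-3-oxocyclopentane-1-carboxylate | COC(=O)[C@H]1CCC(=O)[C@]1(O)COCc1ccc(OC)cc1 | intermediate
7 | (1S,2R)-2-hydroxy-2-{[(4-methoxybenzyl)oxy]methyl}-3-oxocyclopentane-1-carboxylic acid | OC(=O)[C@H]1CCC(=O)[C@]1(O)COCc1ccc(OC)cc1 | intermediate
8 | (1S,5R)-5-hydroxy-5-{[(4-methoxybenzyl)oxy]methyl}-4-oxocyclopent-2-ene-1-carboxylic acid | OC(=O)[C@H]1C=CC(=O)[C@]1(O)COCc1ccc(OC)cc1 | intermediate
9 | methyl propiolate | C#CC(=O)OC | starting material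
10 | DABCO-derived ammonium ester enolate: carboxylate of 8 bound through O2 to C3, which also carries the quaternised DABCO nitrogen; C4 is the enolate carbon | COC([O-])=CC(OC(=O)[C@H]1C=CC(=O)[C@]1(O)COCc1ccc(OC)cc1)[N+]12CCN(CC1)CC2 | intermediate (not isolated)
11 | methyl (4aS,7R,7aS)-7-hydroxy-7-{[(4-methoxybenzyl)oxy]methyl}-1,6-dioxo-1,4a,5,6,7,7a-hexahydrocyclopenta[c]pyran-4-carboxylate | O=C1OC=C(C(=O)OC)[C@H]2CC(=O)[C@](O)(COCc3ccc(OC)cc3)[C@@H]12 | intermediate
12 | methyl (4aS,6S,7R,7aS)-6,7-dihydroxy-7-{[(4-methoxybenzyl)oxy]methyl}-1-oxo-1,4a,5,6,7,7a-hexahydrocyclopenta[c]pyran-4-carboxylate | O=C1OC=C(C(=O)OC)[C@H]2C[C@H](O)[C@](O)(COCc3ccc(OC)cc3)[C@@H]12 | intermediate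
13 | methyl (4aS,6S,7R,7aS)-7-{[(4-methoxybenzyl)oxy]methyl}-1-oxo-6,7-bis[(triethylsilyl)oxy]-1,4a,5,6,7,7a-hexahydrocyclopenta[c]pyran-4-carboxylate | O=C1OC=C(C(=O)OC)[C@H]2C[C@H](O[Si](CC)(CC)CC)[C@](O[Si](CC)(CC)CC)(COCc3ccc(OC)cc3)[C@@H]12 | intermediate
14 | (1R,4aS,6S,7R,7aS)-4-(hydroxymethyl)-7-{[(4-methoxybenzyl)oxy]methyl}-6,7-bis[(triethylsilyl)oxy]-1,4a,5,6,7,7a-hexahydrocyclopenta[c]pyran-1-ol | O[C@@H]1OC=C(CO)[C@H]2C[C@H](O[Si](CC)(CC)CC)[C@](O[Si](CC)(CC)CC)(COCc3ccc(OC)cc3)[C@@H]12 | intermediate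
15 | (1R,4aS,6S,7R,7aS)-4-{[(tert-butyldimethylsilyl)oxy]methyl}-7-{[(4-methoxybenzyl)oxy]methyl}-6,7-bis[(triethylsilyl)oxy]-1,4a,5,6,7,7a-hexahydrocyclopenta[c]pyran-1-ol | O[C@@H]1OC=C(CO[Si](C)(C)C(C)(C)C)[C@H]2C[C@H](O[Si](CC)(CC)CC)[C@](O[Si](CC)(CC)CC)(COCc3ccc(OC)cc3)[C@@H]12 | intermediate
16 | (3S)-3-methylpentanoic acid | CC[C@H](C)CC(=O)O | starting material
17 | 1-O-[(3S)-3-methylpentanoyl] derivative of 15, (1S) | CC[C@H](C)CC(=O)O[C@@H]1OC=C(CO[Si](C)(C)C(C)(C)C)[C@H]2C[C@H](O[Si](CC)(CC)CC)[C@](O[Si](CC)(CC)CC)(COCc3ccc(OC)cc3)[C@@H]12 | intermediate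
18 | 17 without the PMB group (free C10–OH) | CC[C@H](C)CC(=O)O[C@@H]1OC=C(CO[Si](C)(C)C(C)(C)C)[C@H]2C[C@H](O[Si](CC)(CC)CC)[C@](O[Si](CC)(CC)CC)(CO)[C@@H]12 | intermediate
19 | (E)-p-coumaric acid | OC(=O)/C=C/c1ccc(O)cc1 | starting material
20 | tert-butyldimethylsilyl (E)-4-[(tert-butyldimethylsilyl)oxy]cinnamate | CC(C)(C)[Si](C)(C)OC(=O)/C=C/c1ccc(O[Si](C)(C)C(C)(C)C)cc1 | intermediate (not isolated)
21 | (E)-4-[(tert-butyldimethylsilyl)oxy]cinnamic acid | OC(=O)/C=C/c1ccc(O[Si](C)(C)C(C)(C)C)cc1 | intermediate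
22 | fully silylated target (C7, C8 TES ethers; C11 and phenol TBS ethers) | CC[C@H](C)CC(=O)O[C@@H]1OC=C(CO[Si](C)(C)C(C)(C)C)[C@H]2C[C@H](O[Si](CC)(CC)CC)[C@](O[Si](CC)(CC)CC)(COC(=O)/C=C/c3ccc(O[Si](C)(C)C(C)(C)C)cc3)[C@@H]12 | intermediate
23 | CNP0241834.1 | CC[C@H](C)CC(=O)O[C@@H]1OC=C(CO)[C@H]2C[C@H](O)[C@](O)(COC(=O)/C=C/c3ccc(O)cc3)[C@@H]12 | target

**Step count.** Total: 14 steps. Longest linear sequence: 13 steps (steps 1–11, 13, 14); step 12 is a one-step side branch.

**Steps most likely to fail**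

Step 5 (proposed new method). The ammonium enolate may lose DABCO faster than it cyclises, because ring closure needs the disfavoured s-cis conformation of the acyloxy tether; the reaction would then stall at open-chain hydroacyloxylation. Reversible addition of DABCO to the enone may also slow turnover. The fallback uses known chemistry, sets out from acid 8 and propiolate 9, and returns at 11. Bromine is added to 9 (CH2Cl2, 0 °C) to give methyl (E)-2,3-dibromoacrylate F1. The caesium salt of 8 (Cs2CO3, DMF, 0 °C) displaces the β-bromide of F1 by vinylic addition–elimination to give the α-bromo enol ester F2. An intramolecular reductive Heck reaction (Pd(OAc)2, PPh3, HCO2Na, Bu4NCl, DMF, 60 °C) then inserts the C4 vinylpalladium across C5=C6 on the tether face, and formate reduces the palladium enolate, which should give 11 with the same cis fusion.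

Step 2. The dynamic kinetic benzoin closure may give insufficient enantio- or diastereocontrol, through a racemic background closure or slow epimerisation at C9, and the carbene may be diverted by acrolein. The fallback sets out from 3 and 4 and returns at 7. The cascade is run with an achiral N-pentafluorophenyl pyrrolidine-fused triazolium salt to give the racemic cis hydroxy ester F3. Saponification (LiOH, THF/H2O) gives the racemic acid F4. Classical resolution by crystallisation with 1-phenylethylamine gives the less soluble salt of the (1S,2R) acid, written here as the diastereomeric salt F5; the amine antipode is chosen to make this the crystalline salt. Acidification releases 7.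

Step 10. Acylation may occur on the minor anomer or on the ring-opened hydroxy dialdehyde tautomer, and DMAP may trigger β-elimination of the C11 silyloxy group from that open form. The fallback sets out from 15 and returns at 17. The lactol is converted with Cl3CCN and catalytic DBU (CH2Cl2, 0 °C) into the anomeric trichloroacetimidate F6. Treatment with acid 16 in toluene, without base, protonates the imidate, and the carboxylate should add to the oxocarbenium ion pair from the convex face (cis to H-9), giving the axial, anomerically stabilised ester 17.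

**Further compounds**

F1 | step 5 | methyl (E)-2,3-dibromoacrylate | COC(=O)/C(Br)=C\Br
F2 | step 5 | methyl 2-bromo-3-{[(1S,5R)-5-hydroxy-5-{[(4-methoxybenzyl)oxy]methyl}-4-oxocyclopent-2-ene-1-carbonyl]oxy}acrylate (alkene geometry inconsequential) | COC(=O)C(Br)=COC(=O)[C@H]1C=CC(=O)[C@]1(O)COCc1ccc(OC)cc1
F3 | step 2 | racemic cis hydroxy ester (6 and its enantiomer) | COC(=O)[C@H]1CCC(=O)[C@]1(O)COCc1ccc(OC)cc1.COC(=O)[C@@H]1CCC(=O)[C@@]1(O)COCc1ccc(OC)cc1
F4 | step 2 | racemic cis hydroxy acid (7 and its enantiomer) | OC(=O)[C@H]1CCC(=O)[C@]1(O)COCc1ccc(OC)cc1.OC(=O)[C@@H]1CCC(=O)[C@@]1(O)COCc1ccc(OC)cc1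
F5 | step 2 | 1-phenylethylammonium salt of the (1S,2R) acid (the amine, a single enantiomer, is written without its stereodescriptor) | [O-]C(=O)[C@H]1CCC(=O)[C@]1(O)COCc1ccc(OC)cc1.CC([NH3+])c1ccccc1
F6 | step 10 | anomeric trichloroacetimidate of 15 (anomer mixture) | N=C(OC1OC=C(CO[Si](C)(C)C(C)(C)C)[C@H]2C[C@H](O[Si](CC)(CC)CC)[C@](O[Si](CC)(CC)CC)(COCc3ccc(OC)cc3)[C@@H]12)C(Cl)(Cl)Cl
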